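## Analysis of the target

Target 19 is a dihydroflavonol methyl ether: a chroman-4-one (ring A fused to the pyranone ring C) with a 3-hydroxy-4-methoxyphenyl ring B on C2 and a methoxy group on C3. Ring A carries free hydroxyls on C5 and C6, a methoxy group on C7 and hydrogen on C8. The six peripheral oxygens therefore fall into three phenols (O5, O6, O3') and three methyl ethers (O3, O7, O4'). The only stereocentres are C2 (R) and C3 (R), adjacent, with the aryl and methoxy groups trans and both equatorial on ring C. The descriptor at C3 is R only because of the C4 carbonyl; the same spatial arrangement in a flavan without the ketone is 3S. The β-aryloxy ketone is the sensitive part: base enolises C3 and expels the phenoxide O1, opening ring C to a chalcone-type enone and scrambling both centres; the free C5/C6 catechol is air-sensitive. The synthesis is hard on three counts: two contiguous centres must be set in absolute sense without a directing handle, they must survive the introduction of the C4 carbonyl and the O3 methyl group, and O5/O6 must be told apart from O7 on one ring. The strategy rests on O1, C8a, C4a and C4 forming a four-atom oxa-diene (an ortho-quinone methide of ring A) and C2–C3 forming a two-carbon unit that carries ring B and the C3 oxygen. Ring C and both centres can then arise in one [4+2] cycloaddition at the flavan oxidation level, where nothing is epimerisable.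

## Retrosynthetic reasoning

**Last step and protecting groups.** The final operation on 19 should be neutral, because the free dihydroflavonol tolerates neither base nor strong Lewis acid. The three phenols are therefore carried as benzyl ethers in ketone 18 and released together by hydrogenolysis, while O3, O7 and O4' are methyl ethers from the start. Methyl ethers on O5 and O6 were ruled out. Chelation to the C4 carbonyl would single out the O5 methyl for Lewis-acid cleavage, but the O6 methyl would then have to be distinguished from those on O7 and O4' and from the O3 methyl, which chelates to the same carbonyl.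

**C4 carbonyl.** The two C4–O bonds are cut next: ketone 18 comes from carbinol 17 by alcohol oxidation, and 17 from flavan 16 by benzylic oxidation. C4 is the right place for a late C–H oxidation because it sits on ring A ortho to O5 and O1 and para to O7, so hydride abstraction there gives the best-stabilised cation. The gain is that the cycloaddition can use an unsubstituted methide carbon, and the sensitive β-aryloxy ketone appears only two steps before the end. The forward steps must leave C2, C3 and three benzyl ethers alone.

**O3 methyl group.** The O3–CH3 bond is cut at the flavan stage: 16 comes from alcohol 15, and 15 from pivalate 14. In 15 no C–H is acidic, so alkoxide methylation cannot touch C2 or C3. The same methylation on a 3-hydroxy ketone would pass through the enolate that opens ring C.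

**Ring C (key disconnection).** Flavan ester 14 is cut at C3–C4 and O1–C2, which takes ring C apart into ortho-quinone methide 13 and enol ester 12. Both stereocentres lie on the two-carbon unit, so their relative configuration is stored in the alkene geometry of an achiral compound. The absolute configuration is left to a chiral acid, which also generates 13 from salicyl alcohol 8 by dehydration. The oxygen on the alkene has to be an ester. An enol ether would direct attack to the aryl-bearing carbon and put its oxygen on C2. The acyl group turns the oxygen lone pair down far enough that the para-methoxyphenyl group decides where the positive charge goes, so C3–C4 forms first and the aryl group ends on C2. The forward reaction has to outrun self-condensation of 13 and deliver one enantiomer of the trans adduct.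

**Ring B partner.** Enol ester 12 is cut at the vinylic C–O bond to trifluoroborate 11, and through boronate 10 at the C=C bond to aldehyde 9. Acylating the enolate of the homologous arylacetaldehyde would be shorter on paper but gives no reliable control of geometry. The boron route sets the E geometry in the olefination and passes it on with retention in the C–O coupling.

**Ring A partner.** Salicyl alcohol 8 comes from aldehyde ester 7 by reduction, the benzyl ethers of 7 from catechol 6, and 6 from trimethoxy ester 4 by two chelation-directed ether cleavages through 5. Ester 4 comes from hydroxy aldehyde 3, and 3 from the symmetrical phenol 1 by ortho-formylation through 2. This is where O5/O6 are told apart from O7. The formyl group that becomes C4 sits next to the future O5 and steers cleavage to that methyl group and then to its neighbour, leaving the remote one. A phenol already carrying two benzyl ethers and one methyl ether would have required a choice between two nearly identical ortho positions in the formylation; the symmetry of 1 removes that question. The phenol that becomes O1 is masked as an ester during the ether cleavage so that it does not occupy the formyl oxygen. The ester survives the Lewis acid and falls in the same hydride step that reduces the aldehyde.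

## Alternatives that were turned down

**Alternative 1:** Dihydroxylation of a flav-3-ene. The C3–O and C4–O bonds are cut, leading from diol A1, (2R,3S,4S)-2-[3-(benzyloxy)-4-methoxyphenyl]-5,6,7-trimethoxychroman-3,4-diol, back to flavene A2, (2S)-2-[3-(benzyloxy)-4-methoxyphenyl]-5,6,7-trimethoxy-2H-chromene. The forward key step is an osmium-catalysed syn-dihydroxylation (OsO4 with an amine N-oxide as reoxidant) on the face of the C3=C4 bond opposite the C2 aryl group.
- For: the step is thoroughly known, the facial control by the C2 aryl group is dependable, and the C4 oxygen arrives without a C–H oxidation. On reliability of the key step this alternative is stronger than the chosen one.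
- Against: A2 must already be one enantiomer, so the real problem, the absolute configuration at C2, is only moved upstream. 2-Aryl-2H-chromenes can also lose it by reversible electrocyclic opening of the pyran ring. A1 has two secondary hydroxyls to differentiate. Methylating O3 needs either extra protection of O4 or is done on the 3-hydroxy ketone, where base opens ring C. The trimethoxy ring A still needs cleavage at O5 and O6 only.
- Comparison: the chosen strategy gives both centres from achiral partners in one step and a non-epimerisable stage for the methylation. Alternative 1 is longer once the enantioselective preparation of A2 and the differentiation steps are counted.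

**Alternative 2:** Carbene C–H insertion. The C2–C3 bond is cut, leading from flavanone A3, (2S)-2-[3-(benzyloxy)-4-methoxyphenyl]-5,6,7-trimethoxychroman-4-one, back to diazoketone A4, 1-{2-[(3-(benzyloxy)-4-methoxyphenyl)methoxy]-4,5,6-trimethoxyphenyl}-2-diazoethan-1-one. A chiral dirhodium tetracarboxylate would generate the carbene at C3, which inserts into one enantiotopic benzylic C–H bond of the O–CH2–aryl group and closes ring C.
- For: a C–C bond is made by C–H functionalisation without pre-functionalising C2, C4 is already a ketone, and A4 is quickly assembled. On step count to the ring system it is at least as good as the chosen route.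
- Against: the ether oxygen sits where a five-membered oxonium ylide forms easily, and a [1,2]-benzyl shift to a 2-benzylbenzofuran-3-one is the usual fate of such substrates. Six-membered insertion is the less favoured mode, and an enantioselective version giving flavanones has no close analogy. A3 lacks the C3 oxygen; introducing it requires the enolate, which expels O1 and racemises C2. The trans relation, the methylation on the sensitive ketone and the O5/O6 demethylation all remain.
- Comparison: the chosen strategy sets C2 and C3 together with the C3 oxygen in place and handles them only at the flavan level.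

**Alternative 3:** Aryne annulation. The O1–C8a and C4–C4a bonds are cut, leading from A5, (2R,3R)-2-[3-(benzyloxy)-4-methoxyphenyl]-3,5,6,7-tetramethoxychroman-4-one, back to hydroxy ester A6, methyl (2R,3R)-3-[3-(benzyloxy)-4-methoxyphenyl]-3-hydroxy-2-methoxypropanoate, and aryne A7, 3,4,5-trimethoxybenzyne. A7 would be released by fluoride from silyl triflate A8, 3,4,5-trimethoxy-2-(trimethylsilyl)phenyl trifluoromethanesulfonate. The alkoxide of A6 adds to the aryne carbon remote from the flanking methoxy group, and the resulting aryl anion attacks the ester.
- For: it is the most convergent plan. Both centres and the O3 methyl group are made beforehand in an open chain by established asymmetric chemistry, the regiochemistry of addition to a 3-alkoxyaryne is dependable, and A5 is one deprotection from the target. In step count after the key step it beats the chosen route.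
- Against: under basic fluoride the β-alkoxide of an α-alkoxy ester can fragment by retro-aldol and its α-C–H can epimerise. A hindered secondary benzylic alkoxide is a poor aryne trap, and the aryl anion may be protonated before it acylates. A5 forms under conditions that enolise and open it, and A8 needs several steps. The last step must remove methyl groups from O5 and O6 while keeping those on O7, O3 and O4', which chelation secures only for O5.
- Comparison: the chosen strategy closes ring C under acid at an oxidation level with no labile centre and ends with a neutral hydrogenolysis.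

Key step: step 9

Assumption: the catalyst in step 9 is used as the enantiomer that delivers the (2R,3S) adduct; which one that is cannot be predicted with confidence.

## Route

Step 1
Reactants: 1 3,4,5-trimethoxyphenol
Product: 3 6-hydroxy-2,3,4-trimethoxybenzaldehyde, via 2-(hydroxymethyl)-3,4,5-trimethoxyphenol 2 (not isolated)
Conditions: MgCl2, Et3N, (CH2O)n, MeCN, reflux; then 1 M HCl
Reagents that add atoms: paraformaldehyde (as formaldehyde), C=O
Why: Magnesium-phenoxide-directed ortho-formylation (Casnati–Skattebøl): formaldehyde bound to the magnesium phenoxide is delivered to the ortho carbon to give 2, which a second formaldehyde oxidises by hydride transfer; the two ortho positions of 1 are equivalent, so only one aldehyde can form.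

Step 2
Reactants: 3 6-hydroxy-2,3,4-trimethoxybenzaldehyde
Product: 4 2-formyl-3,4,5-trimethoxyphenyl pivalate
Conditions: PivCl, Et3N, DMAP (cat.), CH2Cl2, 0 °C → rt
Reagents that add atoms: pivaloyl chloride, CC(C)(C)C(Cl)=O
Why: O-Acylation of the phenol; the pivalate keeps this oxygen from binding the Lewis acid in step 3, so the formyl oxygen is free to chelate toward the neighbouring methoxy group, and an aryl ester survives BCl3 where a benzyl or silyl ether would not.

Step 3
Reactants: 4 2-formyl-3,4,5-trimethoxyphenyl pivalate
Product: 6 2-formyl-3,4-dihydroxy-5-methoxyphenyl pivalate, via 2-formyl-3-hydroxy-4,5-dimethoxyphenyl pivalate 5 (not isolated)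
Conditions: BCl3 (3 equiv), CH2Cl2, −78 °C → rt; then H2O
Reagents that add atoms: none
Why: Chelation-controlled aryl methyl ether cleavage: BCl3 held between the formyl oxygen and the ortho methoxy oxygen cleaves that methyl group first (5), the aryloxyboron chloride so formed then binds the adjacent methoxy oxygen in a five-membered chelate and cleaves it, and the remote methoxy group (the future O7) has no such assistance; the same pattern is known for 2,3,4-trimethoxybenzaldehyde.

Step 4
Reactants: 6 2-formyl-3,4-dihydroxy-5-methoxyphenyl pivalate
Product: 7 3,4-bis(benzyloxy)-2-formyl-5-methoxyphenyl pivalate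
Conditions: BnBr (2.5 equiv), K2CO3, DMF, rt → 40 °C, Ar
Reagents that add atoms: benzyl bromide, BrCc1ccccc1
Why: Williamson etherification of both phenols; the hindered pivalate should resist anhydrous carbonate, and exclusion of air protects the catechol until it is alkylated.

Step 5
Reactants: 7 3,4-bis(benzyloxy)-2-formyl-5-methoxyphenyl pivalate
Product: 8 3,4-bis(benzyloxy)-2-(hydroxymethyl)-5-methoxyphenol
Conditions: LiAlH4, THF, 0 °C; then aq. KNaC4H4O6 (potassium sodium tartrate)
Reagents that add atoms: none
Why: Hydride reduction of the aldehyde to the benzylic alcohol and reductive cleavage of the aryl pivalate in one operation; the neutral tartrate work-up avoids premature ionisation of the electron-rich salicyl alcohol, which is used promptly.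

Step 6
Reactants: 9 3-(benzyloxy)-4-methoxybenzaldehyde
Product: 10 2-{(E)-2-[3-(benzyloxy)-4-methoxyphenyl]ethenyl}-4,4,5,5-tetramethyl-1,3,2-dioxaborolane
Conditions: CH2(Bpin)2, LiTMP (lithium 2,2,6,6-tetramethylpiperidide), THF, 0 °C; then 9, −78 °C → rt; then H2O
Reagents that add atoms: bis(pinacolato)borylmethane [2,2'-methylenebis(4,4,5,5-tetramethyl-1,3,2-dioxaborolane)], CC1(C)OB(CB2OC(C)(C)C(C)(C)O2)OC1(C)C
Why: Boron–Wittig olefination: the α-boryl carbanion adds to the aldehyde and syn elimination of a boron–oxygen unit gives the alkenyl boronate, with aryl and the remaining boryl group trans as is usual for aromatic aldehydes.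

Step 7
Reactants: 10 2-{(E)-2-[3-(benzyloxy)-4-methoxyphenyl]ethenyl}-4,4,5,5-tetramethyl-1,3,2-dioxaborolane
Product: 11 potassium {(E)-2-[3-(benzyloxy)-4-methoxyphenyl]ethenyl}trifluoroborate
Conditions: KHF2, MeOH/H2O, rt
Reagents that add atoms: potassium hydrogen difluoride, F.[F-].[K+]
Why: Ligand exchange at boron gives the crystalline trifluoroborate, the boron form used in the copper coupling; the alkene geometry is not touched.

Step 8
Reactants: 11 potassium {(E)-2-[3-(benzyloxy)-4-methoxyphenyl]ethenyl}trifluoroborate
Product: 12 (E)-2-[3-(benzyloxy)-4-methoxyphenyl]ethenyl pivalate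
Conditions: PivOH, CuBr (10 mol %), DMAP (20 mol %), 4 Å MS, O2 (1 atm), MeCN, 40 °C
Reagents that add atoms: pivalic acid, CC(C)(C)C(=O)O
Why: Chan–Lam-type oxidative C–O coupling of an alkenyltrifluoroborate with a carboxylic acid: transmetalation to copper and reductive elimination from a trivalent copper carboxylate proceed with retention, so the E geometry of 11 becomes the E geometry of the enol ester.

Step 9
Reactants: 8 3,4-bis(benzyloxy)-2-(hydroxymethyl)-5-methoxyphenol; 12 (E)-2-[3-(benzyloxy)-4-methoxyphenyl]ethenyl pivalate
Product: 14 (2R,3S)-5,6-bis(benzyloxy)-2-[3-(benzyloxy)-4-methoxyphenyl]-7-methoxychroman-3-yl pivalate, via 4,5-bis(benzyloxy)-3-methoxy-6-methylidenecyclohexa-2,4-dien-1-one 13 (not isolated)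
Conditions: 3,3'-bis(2,4,6-triisopropylphenyl)-1,1'-binaphthyl-2,2'-diyl N-(trifluoromethanesulfonyl)phosphoramide (10 mol %, enantiomer as required for 14), 12 (1.5 equiv), 5 Å MS, toluene, −20 °C → rt, slow addition of 8
Reagents that add atoms: none
Why: Proposed new method: the strongly acidic chiral phosphoramide protonates the benzylic hydroxyl of 8 and water leaves, giving ortho-quinone methide 13, which stays hydrogen-bonded (in the limit ion-paired as the ortho-hydroxybenzyl cation) to the chiral anion; the oxygen donors ortho and para to the methide carbon make this ionisation easy. Enol ester 12 then adds in an inverse-electron-demand hetero-Diels–Alder reaction that is concerted but asynchronous: the pivaloyloxy-bearing alkene carbon bonds to the methide carbon first (C3–C4), positive charge builds on the other alkene carbon, and the phenolic oxygen closes the O1–C2 bond. The closest known reaction types are the chiral Brønsted-acid-catalysed [4+2] cycloaddition of aryl-substituted ortho-quinone methides with styrenes and the thermal cycloaddition of simple ortho-quinone methides with β-substituted styrenes to 2,3-trans flavans; new here are the unsubstituted methide carbon, so that the catalyst must control two centres that both lie on the alkene, and an enol ester as the two-carbon partner. Ring C closes as a six-membered ring by [4+2] cycloaddition (in the stepwise limit a 6-exo-trig capture of the benzylic cation by the phenolic oxygen). C2 and C3 are set together: their trans relation comes from the E geometry of 12 through suprafacial addition, and in the stepwise limit the pivalate carbonyl bridges the cation on one face and leaves the opposite face to O1, which leads to the same trans product. Their absolute configuration comes from the chiral anion bound at the methide oxygen, whose two triisopropylphenyl walls leave one enantiotopic face of the alkene open. The step needs regioselectivity (aryl on C2, oxygen on C3), which the para-methoxy group of ring B secures because it stabilises the benzylic cation far better than the weakly donating acyloxy group stabilises the alternative; it also needs chemoselectivity against self-condensation of 13 at the free C8 position, which the excess of 12 and the slow addition of 8 are meant to secure.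

Step 10
Reactants: 14 (2R,3S)-5,6-bis(benzyloxy)-2-[3-(benzyloxy)-4-methoxyphenyl]-7-methoxychroman-3-yl pivalate
Product: 15 (2R,3S)-5,6-bis(benzyloxy)-2-[3-(benzyloxy)-4-methoxyphenyl]-7-methoxychroman-3-ol
Conditions: LiAlH4, THF, 0 °C → rt
Reagents that add atoms: none
Why: Reductive cleavage of the hindered ester, which is slow to saponify; benzyl and methyl ethers are inert and the flavan has no epimerisable centre.

Step 11
Reactants: 15 (2R,3S)-5,6-bis(benzyloxy)-2-[3-(benzyloxy)-4-methoxyphenyl]-7-methoxychroman-3-ol
Product: 16 (2R,3S)-5,6-bis(benzyloxy)-2-[3-(benzyloxy)-4-methoxyphenyl]-3,7-dimethoxychromane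
Conditions: NaH, MeI, THF/DMF, 0 °C → rt
Reagents that add atoms: iodomethane, CI
Why: Williamson methylation of the secondary alkoxide; with no carbonyl in the molecule neither C2–H nor C3–H is acidic, so the trans arrangement is safe under strong base.

Step 12
Reactants: 16 (2R,3S)-5,6-bis(benzyloxy)-2-[3-(benzyloxy)-4-methoxyphenyl]-3,7-dimethoxychromane
Product: 17 (2R,3S)-5,6-bis(benzyloxy)-2-[3-(benzyloxy)-4-methoxyphenyl]-3,7-dimethoxychroman-4-ol (both C4 epimers)
Conditions: DDQ (2 equiv), CH2Cl2/H2O (18:1), rt
Reagents that add atoms: water, O
Why: Benzylic oxidation by hydride abstraction: DDQ takes hydride from C4, whose cation is stabilised by three oxygen donors of ring A (O5 and O1 ortho, O7 para), and water captures it, as known for O-alkylated flavan-3-ol derivatives; the configuration of the new C4 carbinol does not matter because step 13 removes it.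

Step 13
Reactants: 17 (2R,3S)-5,6-bis(benzyloxy)-2-[3-(benzyloxy)-4-methoxyphenyl]-3,7-dimethoxychroman-4-ol
Product: 18 (2R,3R)-5,6-bis(benzyloxy)-2-[3-(benzyloxy)-4-methoxyphenyl]-3,7-dimethoxychroman-4-one
Conditions: Dess–Martin periodinane, CH2Cl2, 0 °C → rt
Reagents that add atoms: none
Why: Dess–Martin oxidation of the secondary benzylic alcohol under near-neutral conditions; the ketone already has the more stable 2,3-trans diequatorial arrangement and no base is present, so C3 (now α to the carbonyl) is not expected to epimerise, and its descriptor changes to R only through the new priority of C4.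

Step 14
Reactants: 18 (2R,3R)-5,6-bis(benzyloxy)-2-[3-(benzyloxy)-4-methoxyphenyl]-3,7-dimethoxychroman-4-one
Product: 19 (2R,3R)-5,6-dihydroxy-2-(3-hydroxy-4-methoxyphenyl)-3,7-dimethoxychroman-4-one
Conditions: H2 (1 atm), Pd/C (10 wt % palladium metal on carbon), EtOAc/MeOH, rt; work-up under Ar
Reagents that add atoms: none
Why: Hydrogenolysis of the three aryl benzyl ethers under neutral conditions should leave the aryl ketone, the three methyl ethers and both stereocentres untouched; air is excluded on isolation because of the C5/C6 catechol.

## Compound list

1 | 3,4,5-trimethoxyphenol | COc1cc(O)cc(OC)c1OC | starting material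
2 | 2-(hydroxymethyl)-3,4,5-trimethoxyphenol | OCc1c(O)cc(OC)c(OC)c1OC | intermediate (not isolated)
3 | 6-hydroxy-2,3,4-trimethoxybenzaldehyde | O=Cc1c(O)cc(OC)c(OC)c1OC | intermediate
4 | 2-formyl-3,4,5-trimethoxyphenyl pivalate | O=Cc1c(OC(=O)C(C)(C)C)cc(OC)c(OC)c1OC | intermediate
5 | 2-formyl-3-hydroxy-4,5-dimethoxyphenyl pivalate | O=Cc1c(OC(=O)C(C)(C)C)cc(OC)c(OC)c1O | intermediate (not isolated)
6 | 2-formyl-3,4-dihydroxy-5-methoxyphenyl pivalate | O=Cc1c(OC(=O)C(C)(C)C)cc(OC)c(O)c1O | intermediate
7 | 3,4-bis(benzyloxy)-2-formyl-5-methoxyphenyl pivalate | O=Cc1c(OC(=O)C(C)(C)C)cc(OC)c(OCc2ccccc2)c1OCc1ccccc1 | intermediate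
8 | 3,4-bis(benzyloxy)-2-(hydroxymethyl)-5-methoxyphenol | OCc1c(O)cc(OC)c(OCc2ccccc2)c1OCc1ccccc1 | intermediate
9 | 3-(benzyloxy)-4-methoxybenzaldehyde | COc1ccc(C=O)cc1OCc1ccccc1 | starting material
10 | 2-{(E)-2-[3-(benzyloxy)-4-methoxyphenyl]ethenyl}-4,4,5,5-tetramethyl-1,3,2-dioxaborolane | COc1ccc(/C=C/B2OC(C)(C)C(C)(C)O2)cc1OCc1ccccc1 | intermediate
11 | potassium {(E)-2-[3-(benzyloxy)-4-methoxyphenyl]ethenyl}trifluoroborate | COc1ccc(/C=C/[B-](F)(F)F)cc1OCc1ccccc1.[K+] | intermediate
12 | (E)-2-[3-(benzyloxy)-4-methoxyphenyl]ethenyl pivalate | COc1ccc(/C=C/OC(=O)C(C)(C)C)cc1OCc1ccccc1 | intermediate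
13 | 4,5-bis(benzyloxy)-3-methoxy-6-methylidenecyclohexa-2,4-dien-1-one | C=C1C(=O)C=C(OC)C(OCc2ccccc2)=C1OCc1ccccc1 | intermediate (not isolated)
14 | (2R,3S)-5,6-bis(benzyloxy)-2-[3-(benzyloxy)-4-methoxyphenyl]-7-methoxychroman-3-yl pivalate | COc1ccc([C@H]2Oc3cc(OC)c(OCc4ccccc4)c(OCc4ccccc4)c3C[C@@H]2OC(=O)C(C)(C)C)cc1OCc1ccccc1 | intermediate
15 | (2R,3S)-5,6-bis(benzyloxy)-2-[3-(benzyloxy)-4-methoxyphenyl]-7-methoxychroman-3-ol | COc1ccc([C@H]2Oc3cc(OC)c(OCc4ccccc4)c(OCc4ccccc4)c3C[C@@H]2O)cc1OCc1ccccc1 | intermediate
16 | (2R,3S)-5,6-bis(benzyloxy)-2-[3-(benzyloxy)-4-methoxyphenyl]-3,7-dimethoxychromane | COc1ccc([C@H]2Oc3cc(OC)c(OCc4ccccc4)c(OCc4ccccc4)c3C[C@@H]2OC)cc1OCc1ccccc1 | intermediate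
17 | (2R,3S)-5,6-bis(benzyloxy)-2-[3-(benzyloxy)-4-methoxyphenyl]-3,7-dimethoxychroman-4-ol (both C4 epimers) | COc1ccc([C@H]2Oc3cc(OC)c(OCc4ccccc4)c(OCc4ccccc4)c3C(O)[C@@H]2OC)cc1OCc1ccccc1 | intermediate
18 | (2R,3R)-5,6-bis(benzyloxy)-2-[3-(benzyloxy)-4-methoxyphenyl]-3,7-dimethoxychroman-4-one | COc1ccc([C@H]2Oc3cc(OC)c(OCc4ccccc4)c(OCc4ccccc4)c3C(=O)[C@@H]2OC)cc1OCc1ccccc1 | intermediate
19 | (2R,3R)-5,6-dihydroxy-2-(3-hydroxy-4-methoxyphenyl)-3,7-dimethoxychroman-4-one | COc1ccc([C@H]2Oc3cc(OC)c(O)c(O)c3C(=O)[C@@H]2OC)cc1O | target

## Step count and least certain steps

Total step count: 14. Longest linear sequence: 11 steps (steps 1 to 5, then 9 to 14); the ring B branch (steps 6 to 8) joins at step 9.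

**Step 9 (key step, carries the new-method label).**
- What may go wrong: poor enantiofacial discrimination, because the alkene has no hydrogen-bond donor to hold it against the chiral anion and the methide carbon itself carries no substituent.
- Further risks: self-condensation of the methide through electrophilic attack at the free C8 position of unreacted 8; hydrolysis of the enol ester by the water released; capture of the C2 cation by the pivalate carbonyl followed by water instead of by O1.
- Fallback, from 8 and 12, returning at 15: the cycloaddition is run without chiral control, with an achiral acid such as diphenyl hydrogen phosphate or by heating in toluene. This is the known behaviour of ortho-quinone methides toward electron-rich styrenes. It should give 14 together with its mirror image, (2S,3R)-5,6-bis(benzyloxy)-2-[3-(benzyloxy)-4-methoxyphenyl]-7-methoxychroman-3-yl pivalate F1. Hydride cleavage as in step 10 then gives 15 and (2S,3R)-5,6-bis(benzyloxy)-2-[3-(benzyloxy)-4-methoxyphenyl]-7-methoxychroman-3-ol F2, which are separated by preparative chromatography on a chiral stationary phase (amylose tris(3,5-dimethylphenylcarbamate)). Half of the material is given up.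

**Step 3.**
- What may go wrong: the second ether cleavage stalls, or prolonged exposure cleaves the pivalate or the third methyl ether.
- Fallback, from 4, returning at 6: BCl3 is limited to one equivalent at −78 °C so that only the formyl-directed cleavage occurs, and 5 is isolated. Its 2-methoxyphenol unit is then removed oxidatively instead of by Lewis acid. NaIO4 in aqueous acetic acid gives the ortho-quinone 2-formyl-5-methoxy-3,4-dioxocyclohexa-1,5-dien-1-yl pivalate F3, which is reduced at once with Na2S2O4 to catechol 6.

**Step 8.**
- What may go wrong: protodeboronation or oxidative homocoupling of the electron-rich alkenyl boron species, and slow C–O bond formation with the hindered carboxylate.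
- Fallback, from 9, returning at 12: a Wittig reaction with the ylide from (methoxymethyl)triphenylphosphonium chloride and KOtBu gives the enol ether 2-(benzyloxy)-1-methoxy-4-(2-methoxyethenyl)benzene F4 as an E/Z mixture. Acid hydrolysis gives 2-[3-(benzyloxy)-4-methoxyphenyl]acetaldehyde F5. O-Acylation of its enolate with pivaloyl chloride (Et3N, DMAP) gives 12 together with its isomer (Z)-2-[3-(benzyloxy)-4-methoxyphenyl]ethenyl pivalate F6. The E isomer is separated by chromatography, and the Z isomer can be equilibrated with a trace of iodine.

**Step 12.**
- What may go wrong: competing hydride abstraction at C2, which is activated by O1 and the para-methoxyphenyl ring and would destroy the C2 centre through a flav-2-ene or flavylium ion; oxidative loss of a benzyl ether is a lesser risk.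
- Fallback, from 16, returning at 17: C4 is acetoxylated with Pb(OAc)4 (tetravalent lead) in benzene, a metal-bound two-electron oxidation known for O-alkylated flavan-3-ols, to give (2R,3R)-5,6-bis(benzyloxy)-2-[3-(benzyloxy)-4-methoxyphenyl]-3,7-dimethoxychroman-4-yl acetate F7 (both C4 epimers). Methanolysis with K2CO3 in MeOH then gives 17.

**Step 14.**
- What may go wrong: incomplete cleavage of the hindered O5 benzyl ether next to the carbonyl, over-reduction of the aryl ketone, hydrogenolysis of the benzylic C2–O1 bond, or air oxidation of the catechol on work-up.
- Fallback, from 18, returning at 19: the benzyl ethers are removed by Lewis acid instead of hydrogen, with BCl3 and pentamethylbenzene as cation scavenger in CH2Cl2 at −78 °C. Methyl ethers not flanked by a chelating phenoxide should survive at that temperature. No new compound is made.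

## Further compounds

F1 | step 9 | (2S,3R)-5,6-bis(benzyloxy)-2-[3-(benzyloxy)-4-methoxyphenyl]-7-methoxychroman-3-yl pivalate | COc1ccc([C@@H]2Oc3cc(OC)c(OCc4ccccc4)c(OCc4ccccc4)c3C[C@H]2OC(=O)C(C)(C)C)cc1OCc1ccccc1
F2 | step 9 | (2S,3R)-5,6-bis(benzyloxy)-2-[3-(benzyloxy)-4-methoxyphenyl]-7-methoxychroman-3-ol | COc1ccc([C@@H]2Oc3cc(OC)c(OCc4ccccc4)c(OCc4ccccc4)c3C[C@H]2O)cc1OCc1ccccc1
F3 | step 3 | 2-formyl-5-methoxy-3,4-dioxocyclohexa-1,5-dien-1-yl pivalate | O=CC1=C(OC(=O)C(C)(C)C)C=C(OC)C(=O)C1=O
F4 | step 8 | 2-(benzyloxy)-1-methoxy-4-(2-methoxyethenyl)benzene (E/Z mixture) | COC=Cc1ccc(OC)c(OCc2ccccc2)c1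
F5 | step 8 | 2-[3-(benzyloxy)-4-methoxyphenyl]acetaldehyde | COc1ccc(CC=O)cc1OCc1ccccc1
F6 | step 8 | (Z)-2-[3-(benzyloxy)-4-methoxyphenyl]ethenyl pivalate | COc1ccc(/C=C\OC(=O)C(C)(C)C)cc1OCc1ccccc1
F7 | step 12 | (2R,3R)-5,6-bis(benzyloxy)-2-[3-(benzyloxy)-4-methoxyphenyl]-3,7-dimethoxychroman-4-yl acetate (both C4 epimers) | COc1ccc([C@H]2Oc3cc(OC)c(OCc4ccccc4)c(OCc4ccccc4)c3C(OC(C)=O)[C@@H]2OC)cc1OCc1ccccc1
F0 | step 14 | none | none
A1 | alternative 1 | (2R,3S,4S)-2-[3-(benzyloxy)-4-methoxyphenyl]-5,6,7-trimethoxychroman-3,4-diol | COc1ccc([C@H]2Oc3cc(OC)c(OC)c(OC)c3[C@H](O)[C@@H]2O)cc1OCc1ccccc1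
A2 | alternative 1 | (2S)-2-[3-(benzyloxy)-4-methoxyphenyl]-5,6,7-trimethoxy-2H-chromene | COc1ccc([C@H]2Oc3cc(OC)c(OC)c(OC)c3C=C2)cc1OCc1ccccc1
A3 | alternative 2 | (2S)-2-[3-(benzyloxy)-4-methoxyphenyl]-5,6,7-trimethoxychroman-4-one | COc1ccc([C@H]2Oc3cc(OC)c(OC)c(OC)c3C(=O)C2)cc1OCc1ccccc1
A4 | alternative 2 | 1-{2-[(3-(benzyloxy)-4-methoxyphenyl)methoxy]-4,5,6-trimethoxyphenyl}-2-diazoethan-1-one | COc1ccc(COc2cc(OC)c(OC)c(OC)c2C(=O)C=[N+]=[N-])cc1OCc1ccccc1
A5 | alternative 3 | (2R,3R)-2-[3-(benzyloxy)-4-methoxyphenyl]-3,5,6,7-tetramethoxychroman-4-one | COc1ccc([C@H]2Oc3cc(OC)c(OC)c(OC)c3C(=O)[C@@H]2OC)cc1OCc1ccccc1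
A6 | alternative 3 | methyl (2R,3R)-3-[3-(benzyloxy)-4-methoxyphenyl]-3-hydroxy-2-methoxypropanoate | COc1ccc([C@@H](O)[C@@H](OC)C(=O)OC)cc1OCc1ccccc1
A7 | alternative 3 | 3,4,5-trimethoxybenzyne (1,2-didehydro-3,4,5-trimethoxybenzene) | C1#CC(OC)=C(OC)C(OC)=C1
A8 | alternative 3 | 3,4,5-trimethoxy-2-(trimethylsilyl)phenyl trifluoromethanesulfonate | COc1cc(OS(=O)(=O)C(F)(F)F)c([Si](C)(C)C)c(OC)c1OC
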